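**Strategy.** Ring A is disconnected to open chains. Its C2'-OH, C3'-Me and C4'-OMe occupy three neighbouring carbons next to the ester-bearing C1', which is the substitution pattern delivered when a vinylketene meets 1-methoxypropyne. A single photochemical operation on a diazoketone that is already esterified to ring B makes C5'–C6' (Wolff shift), C2'–C3' and C4'–C5' ([2+2]) and C1'–C2' (six-electron closure), so no benzoic acid blocked at both ortho positions ever has to be esterified. The precursor is the ring-B aryl (E)-5-diazo-3-methyl-4-oxopent-2-enoate with its C2 hydroxyl free and hydrogen-bonded to the C1 ester; chlorination at C5', the one unsubstituted aromatic carbon, then completes the target.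

Key step: step 9

Remark on the chemistry: the ring-B C2 hydroxyl is carried free throughout, because it is hydrogen-bonded to the C1 ester and flanked on both sides, and because the key step in any case releases a phenol of the same kind (C2'-OH of ring A) beside the ketene; the mesaconate unit is built as a half-ester, so that the carboxyl on the CH carbon (future depside carbonyl) and the one on the methyl-bearing carbon (future C2') are told apart by construction and not by a rate difference.

**Route**

Step 1
Reactants: 1 methyl 2,4-dihydroxy-3,6-dimethylbenzoate (atraric acid)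
Product: 3 methyl 5-formyl-2,4-dihydroxy-3,6-dimethylbenzoate, via α-chloro ether 2 (not isolated)
Conditions: Cl2CHOMe (1.3 equiv), TiCl4 (2.5 equiv), CH2Cl2, 0 °C to rt; then ice/1 M HCl
Reagents that add atoms: dichloromethyl methyl ether, COC(Cl)Cl; water, O
Why: Rieche formylation (electrophilic aromatic substitution by the TiCl4-activated dichloromethyl ether) should occur at C5, the only unsubstituted ring carbon, which is ortho to the C4 hydroxyl and para to the C2 hydroxyl, and the aqueous quench hydrolyses α-chloro ether 2 to the aldehyde.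

Step 2
Reactants: 3 methyl 5-formyl-2,4-dihydroxy-3,6-dimethylbenzoate
Product: 5 methyl 2,4-dihydroxy-3,5,6-trimethylbenzoate, via benzylic alcohol 4 (not isolated)
Conditions: H2 (3 atm), Pd/C (10%), AcOH, 40 °C
Reagents that add atoms: none
Why: Catalytic hydrogenation reduces the aldehyde to benzylic alcohol 4, whose C–O bond is activated by the ortho and para hydroxyls and is hydrogenolysed to the methyl group, while the fully substituted ring and the ester should stay untouched.

Step 3
Reactants: 6 tert-butyl 2-bromopropanoate (racemic)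
Product: 8 tert-butyl 2-(triphenyl-λ5-phosphanylidene)propanoate, via phosphonium bromide 7 (not isolated)
Conditions: PPh3, toluene, 90 °C; then 2 M NaOH, CH2Cl2, 0 °C
Reagents that add atoms: triphenylphosphine, c1ccc(cc1)P(c1ccccc1)c1ccccc1
Why: SN2 quaternisation of PPh3 by the α-bromo ester and deprotonation of the ester-stabilised phosphonium salt is the standard preparation of a stabilised Wittig ylide; the stereocentre of 6 is lost.

Step 4
Reactants: 8 tert-butyl 2-(triphenyl-λ5-phosphanylidene)propanoate; 9 glyoxylic acid monohydrate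
Product: 10 (2E)-4-tert-butoxy-3-methyl-4-oxobut-2-enoic acid
Conditions: CH2Cl2, 0 °C to rt; NaHCO3 extraction, then acidification
Reagents that add atoms: none
Why: Wittig olefination of the aldehyde carbon of 9 with the stabilised ylide is E-selective, so CO2H should end up trans to CO2tBu (mesaconate geometry), and the free acid is unambiguously the carboxyl on the CH carbon.

Step 5
Reactants: 5 methyl 2,4-dihydroxy-3,5,6-trimethylbenzoate; 10 (2E)-4-tert-butoxy-3-methyl-4-oxobut-2-enoic acid
Product: 11 methyl 4-{[(2E)-4-tert-butoxy-3-methyl-4-oxobut-2-enoyl]oxy}-2-hydroxy-3,5,6-trimethylbenzoate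
Conditions: DCC (1.1 equiv), DMAP (0.1 equiv), CH2Cl2, 0 °C to rt
Reagents that add atoms: none
Why: Steglich esterification of the unhindered acid should take place at O4 only, because the C2 hydroxyl is tied up in a hydrogen bond to the C1 ester carbonyl and is flanked by the ester and the C3 methyl, whereas the C4 hydroxyl is a free (if di-ortho-methylated) phenol.

Step 6
Reactants: 11 methyl 4-{[(2E)-4-tert-butoxy-3-methyl-4-oxobut-2-enoyl]oxy}-2-hydroxy-3,5,6-trimethylbenzoate
Product: 12 (2E)-4-[3-hydroxy-4-(methoxycarbonyl)-2,5,6-trimethylphenoxy]-2-methyl-4-oxobut-2-enoic acid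
Conditions: TFA/CH2Cl2 (1:3), rt
Reagents that add atoms: none
Why: Acidolysis of the tert-butyl ester (loss of the tert-butyl cation as isobutene) should free the hindered carboxyl without touching the aryl ester, the methyl ester or the E alkene, and ring B has no free position for tert-butylation.

Step 7
Reactants: 12 (2E)-4-[3-hydroxy-4-(methoxycarbonyl)-2,5,6-trimethylphenoxy]-2-methyl-4-oxobut-2-enoic acid
Product: 14 methyl 4-{[(2E)-5-diazo-3-methyl-4-oxopent-2-enoyl]oxy}-2-hydroxy-3,5,6-trimethylbenzoate, via acid chloride 13 (not isolated)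
Conditions: (COCl)2 (1.3 equiv), DMF (cat.), CH2Cl2, 0 °C to rt, evaporate; then TMSCHN2 (2.5 equiv), THF/MeCN (1:1), 0 °C, dark
Reagents that add atoms: (trimethylsilyl)diazomethane, C[Si](C)(C)C=[N+]=[N-]
Why: Acid chloride formation followed by C-acylation of the diazoalkane (first stage of the Arndt–Eistert sequence, the silyl group leaving with chloride) should give the diazoketone, since 13 has no α-hydrogen for ketene formation, its trisubstituted alkene is a slow dipolarophile, and the hydrogen-bonded phenol is neither acylated without base nor methylated without methanol.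

Step 8
Reactants: 15 chloroacetaldehyde dimethyl acetal
Product: 17 1-methoxypropyne, via sodium methoxyacetylide 16 (not isolated)
Conditions: NaNH2 (3.2 equiv), liquid NH3, −35 °C; then MeI (1.0 equiv), −35 °C; H2O, distillation
Reagents that add atoms: iodomethane, CI
Why: Threefold reaction with NaNH2 (loss of methanol and HCl, then deprotonation) gives sodium methoxyacetylide 16, whose carbon is alkylated by iodomethane in an SN2 reaction, the established route to 1-alkoxyalk-1-ynes from chloroacetaldehyde acetals.

Step 9
Reactants: 14 methyl 4-{[(2E)-5-diazo-3-methyl-4-oxopent-2-enoyl]oxy}-2-hydroxy-3,5,6-trimethylbenzoate; 17 1-methoxypropyne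
Product: 22 methyl 2-hydroxy-4-[(2-hydroxy-4-methoxy-3,6-dimethylbenzoyl)oxy]-3,5,6-trimethylbenzoate, via vinylketene 18 (not isolated), via cyclobutenone 19 (not isolated), via dienylketene 20 (not isolated), via cyclohexadienone 21 (not isolated)
Conditions: 17 (3 equiv), ClCH2CH2Cl (0.1 M), argon, hν (365 nm), 20 °C; then 80 °C
Reagents that add atoms: none
Why: Light expels N2 from 14 and the alkenyl group shifts to the carbene carbon (Wolff rearrangement, new C5'–C6' bond) to give vinylketene 18, across whose ketene C=C the electron-rich alkyne 17 adds in a [2+2] cycloaddition (C2'–C3' and C4'–C5') to give 4-alkenylcyclobutenone 19. Four-electron electrocyclic opening of 19 gives dienylketene 20, which closes ring A as a six-membered carbocycle by six-electron electrocyclisation between the ketene carbon C2' and the ester-bearing alkene terminus C1', and enolisation of dienone 21 gives the phenol; this is the Danheiser benzannulation in its diazoketone (photo-Wolff) form, which is established for alkoxyalkynes. No stereocentre has to be controlled, since the sp3 centres of 19 and 21 vanish on ring opening and aromatisation. The step needs one regiochemistry in the [2+2] event, secured by polarity matching: the nucleophilic methyl-bearing carbon of the ynol ether bonds to the electrophilic ketene carbonyl carbon, which places C3'-Me between C2'-OH and C4'-OMe. It also needs the E alkene of 14, which keeps the aryloxycarbonyl group turned away from the forming bond and unable to capture the ketene as a pyranone. The excess of 17 and irradiation at 365 nm, where the diazo enone absorbs but the aryl ester and salicylate chromophores do not, should keep the hydrogen-bonded phenols and the ester linkage out of the reaction.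

Step 10
Reactants: 22 methyl 2-hydroxy-4-[(2-hydroxy-4-methoxy-3,6-dimethylbenzoyl)oxy]-3,5,6-trimethylbenzoate
Product: 23 methyl 4-[(3-chloro-6-hydroxy-4-methoxy-2,5-dimethylbenzoyl)oxy]-2-hydroxy-3,5,6-trimethylbenzoate
Conditions: SO2Cl2 (1.05 equiv), CH2Cl2, 0 °C, dark
Reagents that add atoms: sulfuryl chloride, O=S(=O)(Cl)Cl
Why: Electrophilic aromatic chlorination should hit C5' only, since it is the single aromatic C–H of the molecule and lies para to the C2' hydroxyl and ortho to the C4' methoxy group, whereas ring B is fully substituted and less electron-rich.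

**Compound list**

1 | methyl 2,4-dihydroxy-3,6-dimethylbenzoate (atraric acid) | COC(=O)c1c(C)cc(O)c(C)c1O | starting material
2 | methyl 5-[chloro(methoxy)methyl]-2,4-dihydroxy-3,6-dimethylbenzoate (racemic α-chloro ether) | COC(=O)c1c(C)c(C(Cl)OC)c(O)c(C)c1O | intermediate
3 | methyl 5-formyl-2,4-dihydroxy-3,6-dimethylbenzoate | COC(=O)c1c(C)c(C=O)c(O)c(C)c1O | intermediate
4 | methyl 2,4-dihydroxy-5-(hydroxymethyl)-3,6-dimethylbenzoate | COC(=O)c1c(C)c(CO)c(O)c(C)c1O | intermediate
5 | methyl 2,4-dihydroxy-3,5,6-trimethylbenzoate | COC(=O)c1c(C)c(C)c(O)c(C)c1O | intermediate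
6 | tert-butyl 2-bromopropanoate (racemic) | CC(Br)C(=O)OC(C)(C)C | starting material
7 | (1-tert-butoxy-1-oxopropan-2-yl)triphenylphosphonium bromide (racemic) | CC(C(=O)OC(C)(C)C)[P+](c1ccccc1)(c1ccccc1)c1ccccc1.[Br-] | intermediate
8 | tert-butyl 2-(triphenyl-λ5-phosphanylidene)propanoate | CC(C(=O)OC(C)(C)C)=P(c1ccccc1)(c1ccccc1)c1ccccc1 | intermediate
9 | glyoxylic acid monohydrate (2,2-dihydroxyacetic acid) | OC(O)C(=O)O | starting material
10 | (2E)-4-tert-butoxy-3-methyl-4-oxobut-2-enoic acid | OC(=O)/C=C(\C)C(=O)OC(C)(C)C | intermediate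
11 | methyl 4-{[(2E)-4-tert-butoxy-3-methyl-4-oxobut-2-enoyl]oxy}-2-hydroxy-3,5,6-trimethylbenzoate | COC(=O)c1c(C)c(C)c(OC(=O)/C=C(\C)C(=O)OC(C)(C)C)c(C)c1O | intermediate
12 | (2E)-4-[3-hydroxy-4-(methoxycarbonyl)-2,5,6-trimethylphenoxy]-2-methyl-4-oxobut-2-enoic acid | COC(=O)c1c(C)c(C)c(OC(=O)/C=C(\C)C(=O)O)c(C)c1O | intermediate
13 | methyl 4-{[(2E)-4-chloro-3-methyl-4-oxobut-2-enoyl]oxy}-2-hydroxy-3,5,6-trimethylbenzoate | COC(=O)c1c(C)c(C)c(OC(=O)/C=C(\C)C(=O)Cl)c(C)c1O | intermediate
14 | methyl 4-{[(2E)-5-diazo-3-methyl-4-oxopent-2-enoyl]oxy}-2-hydroxy-3,5,6-trimethylbenzoate (key-step precursor) | COC(=O)c1c(C)c(C)c(OC(=O)/C=C(\C)C(=O)C=[N+]=[N-])c(C)c1O | intermediate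
15 | chloroacetaldehyde dimethyl acetal (2-chloro-1,1-dimethoxyethane) | COC(CCl)OC | starting material
16 | sodium methoxyacetylide | COC#[C-].[Na+] | intermediate
17 | 1-methoxypropyne | CC#COC | intermediate
18 | methyl 2-hydroxy-3,5,6-trimethyl-4-{[(2E)-3-methyl-5-oxopenta-2,4-dienoyl]oxy}benzoate (vinylketene) | COC(=O)c1c(C)c(C)c(OC(=O)/C=C(\C)C=C=O)c(C)c1O | intermediate
19 | methyl 2-hydroxy-4-{[(2E)-3-(2-methoxy-3-methyl-4-oxocyclobut-2-en-1-yl)but-2-enoyl]oxy}-3,5,6-trimethylbenzoate (racemic cyclobutenone) | COC(=O)c1c(C)c(C)c(OC(=O)/C=C(\C)C2C(=O)C(C)=C2OC)c(C)c1O | intermediate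
20 | methyl 2-hydroxy-4-{[(2E,4E)-5-methoxy-3,6-dimethyl-7-oxohepta-2,4,6-trienoyl]oxy}-3,5,6-trimethylbenzoate (dienylketene) | COC(=O)c1c(C)c(C)c(OC(=O)/C=C(\C)/C=C(/OC)C(C)=C=O)c(C)c1O | intermediate
21 | methyl 2-hydroxy-4-{[(4-methoxy-2,5-dimethyl-6-oxocyclohexa-2,4-dien-1-yl)carbonyl]oxy}-3,5,6-trimethylbenzoate (racemic cyclohexadienone) | COC(=O)c1c(C)c(C)c(OC(=O)C2C(C)=CC(OC)=C(C)C2=O)c(C)c1O | intermediate
22 | methyl 2-hydroxy-4-[(2-hydroxy-4-methoxy-3,6-dimethylbenzoyl)oxy]-3,5,6-trimethylbenzoate (key-step product) | COC(=O)c1c(C)c(C)c(OC(=O)c2c(C)cc(OC)c(C)c2O)c(C)c1O | intermediate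
23 | methyl 4-[(3-chloro-6-hydroxy-4-methoxy-2,5-dimethylbenzoyl)oxy]-2-hydroxy-3,5,6-trimethylbenzoate | COC(=O)c1c(C)c(C)c(OC(=O)c2c(C)c(Cl)c(OC)c(C)c2O)c(C)c1O | target

**Step count**

Total: 10 steps. Longest linear sequence: 7 steps (1, 2, 5, 6, 7, 9, 10 from atraric acid; equally 3, 4, 5, 6, 7, 9, 10 from tert-butyl 2-bromopropanoate).

**Steps most likely to fail, with fallbacks**

Most at risk is step 9. The vinylketene may be captured by a phenolic hydroxyl or by a second ketene before the alkyne adds. Light-driven E-to-Z isomerisation of the enoate may let the ketene close onto the ester carbonyl. The ester on the vinylketene terminus may also slow the six-electron closure. The fallback is the classical depside assembly, with ring A made first; it sets out from 1 and 5 and comes back to the route at 22. Compound 1 would be methylated at its unchelated O4 (MeI, K2CO3, acetone, reflux) to methyl 2-hydroxy-4-methoxy-3,6-dimethylbenzoate F1. Saponification (KOH, aqueous DMSO, 90 °C) should then give 2-hydroxy-4-methoxy-3,6-dimethylbenzoic acid F2. Condensation of F2 and 5 by trifluoroacetic anhydride in toluene at room temperature (mixed-anhydride esterification at the unchelated O4 of 5) should give 22, which enters step 10.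

Second is step 7. 1,3-Dipolar cycloaddition of the diazoalkane to the electron-poor alkene of 13 (pyrazoline formation) may compete with C-acylation, and 13 may acylate a phenolic hydroxyl. The fallback replaces diazoalkane acylation by diazo transfer; it sets out from 9 and 5 and comes back at 14. Compound 9 would be condensed with butan-2-one (85% H3PO4, 80 °C; acid-catalysed aldol condensation at the methylene carbon) to (2E)-3-methyl-4-oxopent-2-enoic acid F3. Esterification with 5 (DCC, DMAP cat., CH2Cl2) should give methyl 2-hydroxy-3,5,6-trimethyl-4-{[(2E)-3-methyl-4-oxopent-2-enoyl]oxy}benzoate F4. Kinetic enolisation of the methyl ketone (LiN(SiMe3)2, 2.2 equiv, THF, −78 °C, the first equivalent being taken by the phenol) and trifluoroacetylation by CF3CO2CH2CF3 should give methyl 2-hydroxy-3,5,6-trimethyl-4-{[(2E)-7,7,7-trifluoro-3-methyl-4,6-dioxohept-2-enoyl]oxy}benzoate F5. Detrifluoroacetylative diazo transfer (MsN3, Et3N, H2O, MeCN, rt) should then give 14.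

Third is step 1. The two hydroxyls and the ester bind TiCl4, so the ring may be deactivated and formylation may stall, or the Lewis acid may attack the methyl ester. The fallback uses aminomethylation and hydrogenolysis in place of formylation and hydrogenolysis; it sets out from 1 and comes back at 5, so steps 1 and 2 are both replaced. Compound 1 with aqueous formaldehyde and morpholine (EtOH, reflux; phenolic Mannich reaction at C5, the only free ring position) should give methyl 2,4-dihydroxy-3,6-dimethyl-5-(morpholin-4-ylmethyl)benzoate F6. Hydrogenolysis of its benzylic C–N bond (H2, Pd/C, AcOH, 60 °C) should give 5.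

Further compounds
F1 | step 9 | methyl 2-hydroxy-4-methoxy-3,6-dimethylbenzoate | COC(=O)c1c(C)cc(OC)c(C)c1O
F2 | step 9 | 2-hydroxy-4-methoxy-3,6-dimethylbenzoic acid | OC(=O)c1c(C)cc(OC)c(C)c1O
F3 | step 7 | (2E)-3-methyl-4-oxopent-2-enoic acid | CC(=O)/C(C)=C/C(=O)O
F4 | step 7 | methyl 2-hydroxy-3,5,6-trimethyl-4-{[(2E)-3-methyl-4-oxopent-2-enoyl]oxy}benzoate | COC(=O)c1c(C)c(C)c(OC(=O)/C=C(\C)C(C)=O)c(C)c1O
F5 | step 7 | methyl 2-hydroxy-3,5,6-trimethyl-4-{[(2E)-7,7,7-trifluoro-3-methyl-4,6-dioxohept-2-enoyl]oxy}benzoate | COC(=O)c1c(C)c(C)c(OC(=O)/C=C(\C)C(=O)CC(=O)C(F)(F)F)c(C)c1O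
F6 | step 1 | methyl 2,4-dihydroxy-3,6-dimethyl-5-(morpholin-4-ylmethyl)benzoate | COC(=O)c1c(C)c(CN2CCOCC2)c(O)c(C)c1O
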